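The target is cut at the two C–C bonds joining the benzylic carbinol carbon to its two identical CH2O carbons. That fully substituted carbon, bonded to the benzene ring, a hydroxyl and two equal oxymethylene arms, is treated as the carbonyl carbon of an aryl ester that accepts the same O-protected hydroxymethyl carbanion twice. In one operation, methyl 2-methoxy-4-methylbenzoate and two equivalents of (benzyloxymethyl)lithium should give the complete carbinol skeleton with all three oxygens in place. The precursor is a simple benzoate ester carrying the ortho methoxy and para methyl groups; debenzylation and selective primary acylation finish the synthesis.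

Key step: step 3

Remark: the carbinol carbon bears two identical arms, so the target has no stereocentre and no stereocontrol is needed; reagents that contribute carbon atoms are numbered like the other compounds.

Step 1
Reactants: 1 4-methylsalicylic acid; 2 iodomethane
Product: 3 methyl 2-methoxy-4-methylbenzoate
Conditions: MeI (3 equiv), K2CO3 (3 equiv), DMF, rt to 50 °C
Reagents that add atoms: iodomethane 2, CI
Why: Williamson-type SN2 O-methylation, in which K2CO3 in DMF generates the carboxylate and the hydrogen-bonded, less reactive phenoxide, and excess iodomethane with mild warming should alkylate both oxygens, there being no other nucleophilic site.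

Step 2
Reactants: 4 tributyltin hydride; 5 benzyl chloromethyl ether
Product: 7 (benzyloxymethyl)tributylstannane, via tributylstannyllithium 6 (not isolated)
Conditions: LiN(i-Pr)2 (1.0 equiv, commercial solution), THF, 0 °C; then 5 (1.0 equiv), –78 °C to rt
Reagents that add atoms: benzyl chloromethyl ether 5, ClCOCc1ccccc1
Why: Deprotonation of the Sn–H bond by the amide base gives the stannyl anion 6, which should displace chloride from the very reactive α-chloro ether in an SN2 alkylation of a stannyllithium, the standard entry to alkoxymethylstannanes.

Step 3
Reactants: 3 methyl 2-methoxy-4-methylbenzoate; 7 (benzyloxymethyl)tributylstannane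
Product: 10 1,3-bis(benzyloxy)-2-(2-methoxy-4-methylphenyl)propan-2-ol, via (benzyloxymethyl)lithium 8 (not isolated), via benzyloxymethyl aryl ketone 9 (not isolated)
Conditions: 7 (3.0 equiv), n-BuLi (2.9 equiv), THF, –78 °C; then 3 (1.0 equiv) in THF, –78 °C to –40 °C; then H2O
Reagents that add atoms: (benzyloxymethyl)tributylstannane 7, CCCC[Sn](CCCC)(CCCC)COCc1ccccc1 (delivers two CH2OCH2Ph units as 8, [Li]COCc1ccccc1)
Why: Tin–lithium exchange of 7 with n-BuLi, run with a small deficit of n-BuLi so that no butyllithium remains to attack the ester, should give the α-alkoxy organolithium 8 and inert Bu4Sn. Reagent 8 adds to the ester carbonyl of 3, the tetrahedral lithium alkoxide expels LiOMe to give the α-benzyloxy ketone 9, and 9, a better electrophile than 3, should capture a second equivalent of 8 to give the tertiary lithium alkoxide that is protonated on quench. The closest known reaction type is the carbonyl addition of alkoxymethyllithium reagents generated from stannanes, merged with the classical double addition of organolithiums to esters. No ring is closed and no stereocentre arises, since the two arms introduced are identical. The selectivity required is 1,2-addition to 9 in preference to deprotonation of its CH2 group; the low temperature, the excess of 8 and lithium chelation through the α-benzyloxy and ortho methoxy oxygens, which keeps the carbonyl activated, should secure it. The aryl methyl ether and the ring methyl group should not be metalated at –78 °C.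

Step 4
Reactants: 10 1,3-bis(benzyloxy)-2-(2-methoxy-4-methylphenyl)propan-2-ol
Product: 11 2-(2-methoxy-4-methylphenyl)propane-1,2,3-triol
Conditions: H2 (1 atm), Pd(OH)2 on carbon, EtOAc/EtOH, rt
Reagents that add atoms: none
Why: Catalytic hydrogenolysis of benzyl ethers, in which the two unhindered primary O-benzyl bonds should cleave readily in neutral medium, whereas the tertiary benzylic C–OH bond is shielded by the ortho methoxy group, deactivated by its two β-oxygen substituents and not acid-activated, and the aryl methyl ether and arene are inert.

Step 5
Reactants: 11 2-(2-methoxy-4-methylphenyl)propane-1,2,3-triol; 12 isobutyric anhydride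
Product: 13 2-hydroxy-2-(2-methoxy-4-methylphenyl)propane-1,3-diyl bis(2-methylpropanoate)
Conditions: (i-PrCO)2O (2.2 equiv), pyridine, DMAP (5 mol%), CH2Cl2, 0 °C to rt
Reagents that add atoms: isobutyric anhydride 12, CC(C)C(=O)OC(=O)C(C)C
Why: Chemoselective DMAP-catalysed esterification with an anhydride, in which the two primary hydroxyls should react far faster than the tertiary benzylic hydroxyl buried between the ortho-substituted arene and two CH2O groups, so a slight excess of a moderately bulky anhydride at low temperature should stop at the diester.

Compound list
1 | 4-methylsalicylic acid (2-hydroxy-4-methylbenzoic acid) | Cc1ccc(C(=O)O)c(O)c1 | starting material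
2 | iodomethane | CI | starting material
3 | methyl 2-methoxy-4-methylbenzoate | COC(=O)c1ccc(C)cc1OC | intermediate
4 | tributyltin hydride | CCCC[SnH](CCCC)CCCC | starting material
5 | benzyl chloromethyl ether | ClCOCc1ccccc1 | starting material
6 | tributylstannyllithium (formed in the flask, not isolated) | [Li][Sn](CCCC)(CCCC)CCCC | intermediate
7 | (benzyloxymethyl)tributylstannane | CCCC[Sn](CCCC)(CCCC)COCc1ccccc1 | intermediate
8 | (benzyloxymethyl)lithium (formed in the flask, not isolated) | [Li]COCc1ccccc1 | intermediate
9 | 2-(benzyloxy)-1-(2-methoxy-4-methylphenyl)ethan-1-one (formed in the flask, not isolated) | COc1cc(C)ccc1C(=O)COCc1ccccc1 | intermediate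
10 | 1,3-bis(benzyloxy)-2-(2-methoxy-4-methylphenyl)propan-2-ol | COc1cc(C)ccc1C(O)(COCc1ccccc1)COCc1ccccc1 | intermediate
11 | 2-(2-methoxy-4-methylphenyl)propane-1,2,3-triol | COc1cc(C)ccc1C(O)(CO)CO | intermediate
12 | isobutyric anhydride | CC(C)C(=O)OC(=O)C(C)C | starting material
13 | 2-hydroxy-2-(2-methoxy-4-methylphenyl)propane-1,3-diyl bis(2-methylpropanoate) | COc1cc(C)ccc1C(O)(COC(=O)C(C)C)COC(=O)C(C)C | target

Total step count: 5.
Longest linear sequence: 4 steps (step 1 or step 2, then steps 3, 4 and 5).

Steps most likely to fail

Step 3. The basic carbanion may deprotonate the intermediate ketone instead of adding to it, so that the sequence stalls after the first addition. The reagent may also decay by a 1,2-Wittig shift before it is consumed. The fallback sets out from ester 3 and builds the two arms one after the other, coming back to the route at triol 11. Ester 3 would be converted with MeNH(OMe)·HCl and i-PrMgCl in THF into the Weinreb amide N,2-dimethoxy-N,4-dimethylbenzamide F1. About one equivalent of 8 (from 7 and n-BuLi, –78 °C) should then give ketone 9 cleanly, because the chelated tetrahedral adduct survives until work-up; 9 is isolated here. Wittig methylenation (Ph3PCH3Br, KOt-Bu, THF) should give 1-[3-(benzyloxy)prop-1-en-2-yl]-2-methoxy-4-methylbenzene F2. Dihydroxylation with catalytic OsO4 and NMO in acetone/H2O should give racemic 3-(benzyloxy)-2-(2-methoxy-4-methylphenyl)propane-1,2-diol F3. Its single stereocentre disappears on hydrogenolysis (H2, Pd(OH)2 on carbon), which gives 11.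

Step 4. Reduction may run past the benzyl ethers and cleave the tertiary benzylic C–O bond of the electron-rich arene, or stall after loss of one benzyl group. The fallback replaces the reductive unmasking by an oxidative one; it sets out from tributyltin hydride 4 (with ester 3 as partner) and comes back at triol 11. Stannyllithium 6 (from 4 and LiN(i-Pr)2) would be added to paraformaldehyde to give (tributylstannyl)methanol F4. Alkylation with NaH and 4-methoxybenzyl chloride (catalytic Bu4NI, THF/DMF) should give tributyl{[(4-methoxybenzyl)oxy]methyl}stannane F5. Exchange with n-BuLi gives {[(4-methoxybenzyl)oxy]methyl}lithium F6. Under the conditions of step 3 this should add twice to 3, through 2-[(4-methoxybenzyl)oxy]-1-(2-methoxy-4-methylphenyl)ethan-1-one F7, to give 1,3-bis[(4-methoxybenzyl)oxy]-2-(2-methoxy-4-methylphenyl)propan-2-ol F8. DDQ in CH2Cl2/pH 7 buffer at 0 °C should then release 11; any 4-methoxybenzylidene acetal formed with the tertiary hydroxyl would be hydrolysed with aqueous AcOH.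

Step 5. Chemoselectivity may be lost through acylation of the tertiary hydroxyl under DMAP catalysis, or the reaction may stall at the mono-ester because the primary hydroxyls are neopentyl-like. The fallback sets out from triol 11 and comes back at target 13. It uses enzymatic transesterification in place of chemical acyl transfer: immobilised Candida antarctica lipase B with vinyl isobutyrate in tert-butyl methyl ether at 40 °C. Lipases do not acylate tertiary alcohols, and the irreversible vinyl ester donor should carry both primary positions to the diester.

Further compounds
F1 | step 3 | N,2-dimethoxy-N,4-dimethylbenzamide | CON(C)C(=O)c1ccc(C)cc1OC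
F2 | step 3 | 1-[3-(benzyloxy)prop-1-en-2-yl]-2-methoxy-4-methylbenzene | C=C(COCc1ccccc1)c1ccc(C)cc1OC
F3 | step 3 | racemic 3-(benzyloxy)-2-(2-methoxy-4-methylphenyl)propane-1,2-diol | COc1cc(C)ccc1C(O)(CO)COCc1ccccc1
F4 | step 4 | (tributylstannyl)methanol | CCCC[Sn](CCCC)(CCCC)CO
F5 | step 4 | tributyl{[(4-methoxybenzyl)oxy]methyl}stannane | CCCC[Sn](CCCC)(CCCC)COCc1ccc(OC)cc1
F6 | step 4 | {[(4-methoxybenzyl)oxy]methyl}lithium | [Li]COCc1ccc(OC)cc1
F7 | step 4 | 2-[(4-methoxybenzyl)oxy]-1-(2-methoxy-4-methylphenyl)ethan-1-one | COc1ccc(COCC(=O)c2ccc(C)cc2OC)cc1
F8 | step 4 | 1,3-bis[(4-methoxybenzyl)oxy]-2-(2-methoxy-4-methylphenyl)propan-2-ol | COc1ccc(COCC(O)(COCc2ccc(OC)cc2)c2ccc(C)cc2OC)cc1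
F0 | step 5 | none | none
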